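Everything rests on disconnecting C1–C10 of the ten-membered ring (C1–C10, germacrane numbering) while reconnecting C3 to C8. Carbons C3 to C8 then form a cyclohexane that coincides with the p-menthane ring of (S)-carvone. This feature lets the contiguous C4–C7 stereotetrad be built on a locked chair, with C8 set trans to C7. An anionic oxy-Cope rearrangement then makes C1–C10, breaks C3–C8, enlarges the ring by four carbons and relays the C8 configuration to the remote C10 methyl centre in one operation. The precursor is a 3-vinyl-8-[(E)-propenyl]cyclohexan-3-ol carrying O4/O5 as an acetonide and O6/O11 as one bridging di-tert-butylsilylene that cannot migrate to the alkoxide.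

Key step: step 9

Assumption: germacrane atom numbers (ring C1–C10, C11 the carbinol carbon of the side chain, C14 the methyl on C10, C15 the methyl on C4) are kept for all intermediates, and a centre that is formed as a mixture and erased later (C4 of the deconjugated ketone, C3 of the carbinol before deoxygenation) is drawn without descriptor.

Step 1
Reactants: 1 (S)-carvone
Product: 2 (5S)-5-(2-hydroxypropan-2-yl)-2-methylcyclohex-2-en-1-one
Conditions: 50% aq. H2SO4, 0 °C
Reagents that add atoms: water, O
Why: Markovnikov acid-catalysed hydration should touch only the electron-rich 1,1-disubstituted alkene, since the protonated enone is deactivated, and it leaves the C7 stereocentre of carvone as it is.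

Step 2
Reactants: 2 (5S)-5-(2-hydroxypropan-2-yl)-2-methylcyclohex-2-en-1-one
Product: 4 (5R)-5-(2-hydroxypropan-2-yl)-2-methylcyclohex-3-en-1-one (C5=C6 alkene; C4 epimers), via dipotassium dienolate 3 (not isolated)
Conditions: KOt-Bu (3 equiv), t-BuOH–THF, 23 °C; inverse quench into 10% aq. AcOH, 0 °C
Reagents that add atoms: none
Why: Under equilibrating conditions the base removes a C6 hydrogen and gives the linearly conjugated dienolate, and its kinetic protonation at the α-carbon C4 (classical deconjugation of a cyclic enone) should move the alkene to C5=C6 without touching C7, material that returns to 2 being recycled.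

Step 3
Reactants: 4 (5R)-5-(2-hydroxypropan-2-yl)-2-methylcyclohex-3-en-1-one
Product: 6 (4S,5R)-4-hydroxy-5-(2-hydroxypropan-2-yl)-2-methylcyclohex-2-en-1-one (C6–OH cis to the C7 side chain), via syn-epoxy ketone 5 (not isolated)
Conditions: VO(acac)2 (cat.), t-BuOOH, CH2Cl2, 0 °C; then Et3N, 23 °C
Reagents that add atoms: tert-butyl hydroperoxide, CC(C)(C)OO
Why: In this homoallylic-alcohol-directed vanadium epoxidation the C11 alkoxide bound to the metal delivers the oxygen to the alkene face that carries the side chain (a pseudo-axial C7 chain meets no syn-axial partner because C3 and C5 are trigonal), and the E1cB opening of the β,γ-epoxy ketone by Et3N keeps the C6–O bond, so C6 is set with its hydroxyl cis to the C7 chain while the C4 mixture is erased.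

Step 4
Reactants: 6 cis-γ-hydroxy enone diol
Product: 7 (6S,7R)-O6,O11-di-tert-butylsilylene enone (six-membered dioxasilinane cis-fused at C6–C7)
Conditions: t-Bu2Si(OTf)2, 2,6-lutidine, CH2Cl2, 0 → 23 °C
Reagents that add atoms: di-tert-butylsilyl bis(trifluoromethanesulfonate), CC(C)(C)[Si](OS(=O)(=O)C(F)(F)F)(OS(=O)(=O)C(F)(F)F)C(C)(C)C
Why: Silylene formation from a 1,3-diol and the silyl bis-triflate should close a six-membered dioxasilinane readily because O6 and the C7 chain are cis, it protects the secondary and the tertiary hydroxyl in one step, ties the O6 substituent away from the C4 methyl group and changes no stereocentre.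

Step 5
Reactants: 7 silylene enone
Product: 8 (4S,5S,6R,7R)-4,5-dihydroxy-3-ketone (O4 and O5 cis to each other and trans to O6 and to the C7 chain)
Conditions: OsO4 (cat.), NMO, citric acid, acetone–H2O, 23 °C
Reagents that add atoms: osmium tetroxide, O=[Os](=O)(=O)=O; N-methylmorpholine N-oxide, C[N+]1([O-])CCOCC1; water, O
Why: The Upjohn dihydroxylation adds both oxygens suprafacially, and approach anti to the pseudo-axial allylic C6–O bond and to the bulky silylene ring should set C4 and C5 together on the face opposite the C7 chain, citric acid keeping the catalytic cycle alive on this electron-poor alkene.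

Step 6
Reactants: 8 dihydroxy ketone
Product: 9 4,5-O-isopropylidene-6,11-O-silylene cyclohexan-3-one
Conditions: Me2C(OMe)2, PPTS (cat.), CH2Cl2, 23 °C
Reagents that add atoms: 2,2-dimethoxypropane, COC(C)(C)OC
Why: Acid-catalysed acetal exchange closes the dioxolane on the cis-vicinal diol, which blocks retro-aldol and α-ketol pathways of the free ketol and leaves the silylene and all stereocentres intact.

Step 7
Reactants: 9 acetonide ketone; 10 (E)-1-bromopropene
Product: 12 (8R)-8-[(E)-prop-1-enyl] ketone (propenyl equatorial; trans to the C7 chain), via lithium enolate 11 (not isolated)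
Conditions: LiHMDS (2.2 equiv), Pd2(dba)3 (cat.), P(t-Bu)3 (cat.), THF–toluene, 0 → 23 °C; pH 7 buffer, −20 °C
Reagents that add atoms: (E)-1-bromopropene, C/C=C/Br
Why: This is a palladium-catalysed α-alkenylation of a ketone enolate (oxidative addition of the alkenyl bromide to zerovalent palladium with retention of the E geometry, enolate transfer, reductive elimination): only C8 can enolise because C4 is quaternary, the lower face of C8 is closed by the syn-axial C4 methyl group and C6–O bond, and α-protonation of the product dienolate held by the excess base should leave the propenyl group equatorial and trans to the C7 chain.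

Step 8
Reactants: 12 C8-propenyl ketone; 13 vinylmagnesium bromide
Product: 14 (3R,4S,5S,6R,7R,8R)-3-vinyl-8-[(E)-prop-1-enyl]cyclohexan-3-ol bearing the 4,5-acetonide and the 6,11-silylene (C3–OH axial; both alkenyl groups equatorial)
Conditions: CeCl3 (anhydrous), 13, THF, −78 °C; then H2O
Reagents that add atoms: vinylmagnesium bromide, C=C[Mg]Br
Why: The weakly basic organocerium reagent adds 1,2 without enolising the doubly activated C8–H, and because the axial trajectory is closed by the syn-axial C5–O bond and the dioxolane on that face, the vinyl group should enter equatorially and set C3 with an axial hydroxyl and the two alkenyl groups trans-diequatorial.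

Step 9
Reactants: 14 3-vinyl-8-propenyl cyclohexanol
Product: 17 (4S,5S,6R,7R,10S,8E)-cyclodec-8-en-3-one bearing the 4,5-acetonide and the 6,11-silylene, via potassium alkoxide 15 (not isolated), via potassium enolate 16 (not isolated)
Conditions: KH, 18-crown-6, THF, 0 → 23 °C; then sat. aq. NH4Cl, −78 °C
Reagents that add atoms: none
Why: KH with 18-crown-6 turns the axial C3 hydroxyl into a dissociated potassium alkoxide, whose donation into the C3–C8 bond lets the concerted [3,3] shift run near room temperature; the closest known reaction type is the anionic oxy-Cope rearrangement of trans-1,2-dialkenylcyclohexanols to (E)-cyclodec-5-enones. The ten-membered ring arises by four-carbon ring expansion, C1–C10 being made while C3–C8 is broken inside a six-centre chair array (C1, C2, C3, C8, C9, C10) that is trans-fused to the cyclohexane chair, so no end-to-end cyclisation is involved. C10 is the only new stereocentre and is controlled by chirality transfer from C8: with both alkenyl groups equatorial only one propenyl rotamer fits the chair, C1 adds to the face of C9=C10 turned towards C3, and the E geometry places C14 pseudo-equatorial, which should give 10S. The same array holds C7 pseudo-equatorial on C8 and therefore should give the E C8=C9 alkene. The step needs face selectivity at C10 and a chair rather than a boat array, and both are secured by the trans C3/C8 relationship, by the chair that keeps the bulky C7 chain equatorial, and by the relief of the syn-axial C4-methyl/C6–O and C3–O/C5–O contacts. Formation of the C2–C3 enolate makes the step irreversible, the quaternary C4 leaves the enolate nothing to eliminate or epimerise, and cold buffered protonation should give the C3 ketone.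

Step 10
Reactants: 17 cyclodec-8-en-3-one
Product: 18 C8–C9 dihydro ketone (all stereocentres as in 17)
Conditions: H2 (1 atm), PtO2 (cat.), EtOAc, 23 °C
Reagents that add atoms: none
Why: Heterogeneous hydrogenation saturates the strained E-alkene and creates no stereocentre, platinum being preferred to palladium because it hardly migrates double bonds and so leaves the allylic C7 and C10 centres alone, while any over-reduction of the ketone only anticipates step 11.

Step 11
Reactants: 18 saturated ketone
Product: 19 C3 carbinol (C3 epimers)
Conditions: LiAlH4, THF, 0 °C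
Reagents that add atoms: none
Why: Hydride reduction of the hindered ketone gives the secondary carbinol needed for radical deoxygenation, and its configuration is irrelevant because C3 becomes a methylene group in step 13.

Step 12
Reactants: 19 C3 carbinol
Product: 21 C3 O-alkyl S-methyl xanthate, via sodium xanthate 20 (not isolated)
Conditions: NaH, CS2, THF, 0 → 23 °C; then MeI
Reagents that add atoms: carbon disulfide, S=C=S; iodomethane, CI
Why: Standard xanthate formation (alkoxide addition to CS2, then S-methylation) activates the neopentyl-type carbinol without placing an ionisable leaving group next to the acetonide.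

Step 13
Reactants: 21 xanthate
Product: 22 (4R,5S,6R,7R,10S)-cyclodecane bearing the 4,5-acetonide and the 6,11-silylene (C3 now CH2)
Conditions: n-Bu3SnH, AIBN (cat.), toluene, 100 °C
Reagents that add atoms: none
Why: In the Barton–McCombie deoxygenation the stannyl radical adds to the thiocarbonyl group, β-scission gives the secondary C3 radical and hydrogen transfer from the stannane closes the chain; the adjacent C4–O ether bond is not a radical leaving group, the ring no longer holds an alkene to cyclise onto, and no stereocentre is involved.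

Step 14
Reactants: 22 silylene acetonide
Product: 23 6,11-diol 4,5-acetonide
Conditions: HF·pyridine, pyridine–THF, 0 → 23 °C
Reagents that add atoms: none
Why: Fluoride-driven cleavage of both Si–O bonds frees the C6 and C11 hydroxyls in one step, and the pyridine buffer keeps the acetonide and the tertiary carbinol safe.

Step 15
Reactants: 23 6,11-diol 4,5-acetonide; 24 angelic acid
Product: 26 6-O-angelate 4,5-acetonide, via mixed anhydride 25 (not isolated)
Conditions: 24, 2,4,6-Cl3C6H2COCl, Et3N, toluene, 23 °C; then 23, 80 °C
Reagents that add atoms: angelic acid, C/C=C(/C)C(=O)O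
Why: Yamaguchi-type mixed-anhydride esterification without nucleophilic catalyst acylates only the secondary C6–OH (the tertiary C11–OH is inert, O4 and O5 are masked), the C6–O bond is not broken so the configuration is kept, and the absence of DMAP and of strong base avoids Z to E isomerisation of the angelate to the tiglate.

Step 16
Reactants: 26 6-O-angelate 4,5-acetonide
Product: 27 CNP0130723.1
Conditions: AcOH–H2O (4:1), 40 °C
Reagents that add atoms: none
Why: Mild acid hydrolysis of the isopropylidene acetal frees the C4 and C5 hydroxyls under conditions too weak to ionise the tertiary carbinols, to isomerise the angelate or to promote acyl migration, and should give the target with the 4R,5S,6R,7R,10S configuration.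

Compound list
1 | (S)-carvone | CC1=CC[C@H](C(C)=C)CC1=O | starting material
2 | (5S)-5-(2-hydroxypropan-2-yl)-2-methylcyclohex-2-en-1-one | CC1=CC[C@H](C(C)(C)O)CC1=O | intermediate
3 | dipotassium salt of the C3–C6 dienolate and C11 alkoxide of 2 | CC1=C([O-])C[C@@H](C(C)(C)[O-])C=C1.[K+].[K+] | intermediate
4 | (5R)-5-(2-hydroxypropan-2-yl)-2-methylcyclohex-3-en-1-one, C4 epimers | CC1C=C[C@H](C(C)(C)O)CC1=O | intermediate
5 | (5S,6R,7R)-5,6-epoxy-3-ketone, oxirane cis to the C7 side chain | CC1[C@@H]2O[C@@H]2[C@H](C(C)(C)O)CC1=O | intermediate
6 | (4S,5R)-4-hydroxy-5-(2-hydroxypropan-2-yl)-2-methylcyclohex-2-en-1-one | CC1=C[C@H](O)[C@H](C(C)(C)O)CC1=O | intermediate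
7 | (6S,7R)-O6,O11-di-tert-butylsilylene enone | CC1=C[C@@H]2O[Si](C(C)(C)C)(C(C)(C)C)OC(C)(C)[C@@H]2CC1=O | intermediate
8 | (4S,5S,6R,7R)-4,5-dihydroxy-6,11-O-silylene cyclohexan-3-one | C[C@]1(O)[C@@H](O)[C@@H]2O[Si](C(C)(C)C)(C(C)(C)C)OC(C)(C)[C@@H]2CC1=O | intermediate
9 | 4,5-O-isopropylidene-6,11-O-silylene cyclohexan-3-one | C[C@]1(OC(C)(C)O2)[C@@H]2[C@@H]3O[Si](C(C)(C)C)(C(C)(C)C)OC(C)(C)[C@@H]3CC1=O | intermediate
10 | (E)-1-bromopropene | C/C=C/Br | starting material
11 | lithium C3–C8 enolate of 9 | C[C@]1(OC(C)(C)O2)[C@@H]2[C@@H]3O[Si](C(C)(C)C)(C(C)(C)C)OC(C)(C)[C@@H]3C=C1[O-].[Li+] | intermediate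
12 | (8R)-8-[(E)-prop-1-enyl] derivative of 9 | C[C@]1(OC(C)(C)O2)[C@@H]2[C@@H]3O[Si](C(C)(C)C)(C(C)(C)C)OC(C)(C)[C@@H]3[C@@H](/C=C/C)C1=O | intermediate
13 | vinylmagnesium bromide | C=C[Mg]Br | starting material
14 | (3R,4S,5S,6R,7R,8R)-3-vinyl-8-[(E)-prop-1-enyl]cyclohexan-3-ol, 4,5-acetonide, 6,11-silylene (key-step precursor) | C[C@]1(OC(C)(C)O2)[C@@H]2[C@@H]3O[Si](C(C)(C)C)(C(C)(C)C)OC(C)(C)[C@@H]3[C@@H](/C=C/C)[C@]1(O)C=C | intermediate
15 | potassium C3 alkoxide of 14 | C[C@]1(OC(C)(C)O2)[C@@H]2[C@@H]3O[Si](C(C)(C)C)(C(C)(C)C)OC(C)(C)[C@@H]3[C@@H](/C=C/C)[C@]1([O-])C=C.[K+] | intermediate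
16 | potassium (Z)-C2–C3 enolate of the ten-membered ring | [K+].[O-]/C1=C\C[C@H](C)/C=C/[C@H]2C(C)(C)O[Si](C(C)(C)C)(C(C)(C)C)O[C@H]2[C@@H]3OC(C)(C)O[C@]13C | intermediate
17 | (4S,5S,6R,7R,10S,8E)-cyclodec-8-en-3-one, 4,5-acetonide, 6,11-silylene (key-step product) | C[C@]1(OC(C)(C)O2)[C@@H]2[C@@H]3O[Si](C(C)(C)C)(C(C)(C)C)OC(C)(C)[C@@H]3/C=C/[C@@H](C)CCC1=O | intermediate
18 | C8–C9 dihydro derivative of 17 | C[C@]1(OC(C)(C)O2)[C@@H]2[C@@H]3O[Si](C(C)(C)C)(C(C)(C)C)OC(C)(C)[C@@H]3CC[C@@H](C)CCC1=O | intermediate
19 | C3 carbinol from 18, C3 epimers | C[C@]1(OC(C)(C)O2)[C@@H]2[C@@H]3O[Si](C(C)(C)C)(C(C)(C)C)OC(C)(C)[C@@H]3CC[C@@H](C)CCC1O | intermediate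
20 | sodium xanthate of 19 | C[C@]1(OC(C)(C)O2)[C@@H]2[C@@H]3O[Si](C(C)(C)C)(C(C)(C)C)OC(C)(C)[C@@H]3CC[C@@H](C)CCC1OC(=S)[S-].[Na+] | intermediate
21 | S-methyl xanthate of 19 | C[C@]1(OC(C)(C)O2)[C@@H]2[C@@H]3O[Si](C(C)(C)C)(C(C)(C)C)OC(C)(C)[C@@H]3CC[C@@H](C)CCC1OC(=S)SC | intermediate
22 | (4R,5S,6R,7R,10S)-3-deoxy cyclodecane, 4,5-acetonide, 6,11-silylene | C[C@]1(OC(C)(C)O2)[C@@H]2[C@@H]3O[Si](C(C)(C)C)(C(C)(C)C)OC(C)(C)[C@@H]3CC[C@@H](C)CCC1 | intermediate
23 | 6,11-diol 4,5-acetonide | C[C@]1(OC(C)(C)O2)[C@@H]2[C@H](O)[C@H](C(C)(C)O)CC[C@@H](C)CCC1 | intermediate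
24 | angelic acid | C/C=C(/C)C(=O)O | starting material
25 | angelic 2,4,6-trichlorobenzoic anhydride | C/C=C(/C)C(=O)OC(=O)c1c(Cl)cc(Cl)cc1Cl | intermediate
26 | 6-O-angelate 4,5-acetonide | C/C=C(/C)C(=O)O[C@@H]1[C@H](C(C)(C)O)CC[C@@H](C)CCC[C@@](C)(OC(C)(C)O2)[C@H]12 | intermediate
27 | CNP0130723.1, (4R,5S,6R,7R,10S)-6-angeloyloxy-germacrane-4,5,11-triol | C/C=C(/C)C(=O)O[C@@H]1[C@H](C(C)(C)O)CC[C@@H](C)CCC[C@@](C)(O)[C@H]1O | target

Total step count: 16. Longest linear sequence: 16 steps, from 1 to 27.

Steps most likely to fail

**Step 9.**
- The dissociated alkoxide may cleave C3–C8 heterolytically instead of rearranging in concert.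
- Part of the flux may pass through a boat array. Either process would erode the transfer of configuration from C8 to C10.
- The enolate or the ketone may also close across the ring during the quench.

The fallback sets out from 14 and keeps the same bond change but removes the charge. TMSOTf and 2,6-lutidine in CH2Cl2 should give the C3 trimethylsilyl ether F1. Heating in degassed o-dichlorobenzene at about 200 °C in base-washed glass should bring about the neutral siloxy-Cope rearrangement to the ring-expanded trimethylsilyl enol ether F2, for which no carbanionic fragmentation is open. K2CO3 in MeOH at 0 °C then releases the ketone, and the route is rejoined at 17.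

**Step 7.**
- Reductive elimination at the congested C8 may be slow.
- The new double bond may migrate into conjugation with the C3 ketone under the basic conditions.

The fallback sets out from 9 and replaces the cross-coupling by alkylation and alkene transposition. LiHMDS and allyl bromide in THF–DMPU at −78 → 0 °C should give the C8-allyl ketone F3, with the allyl group on the open upper face and in the equatorial position. One-position alkene isomerisation with RuHCl(CO)(PPh3)3 in toluene at 80 °C, stopped at the E-propenyl stage, brings the material back at 12.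

**Step 3.**
- The tertiary alcohol may direct the vanadium peroxide poorly, which would give poor facial selectivity.
- The alkene may return into conjugation before it is oxidised.

The fallback sets out from 4 and replaces delivery by inversion.
- m-CPBA buffered with NaHCO3 in CH2Cl2 attacks the face opposite the side chain and should give the anti-epoxy ketone F4.
- Et3N opens it to the trans-γ-hydroxy enone F5.
- A Mitsunobu reaction (4-nitrobenzoic acid, PPh3, DIAD, THF) inverts the secondary allylic carbinol while the tertiary alcohol stays inert, and should give the cis 4-nitrobenzoate F6.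
- K2CO3 in MeOH then releases the diol, and the route is rejoined at 6.

Further compounds
F1 | step 9 | C3 trimethylsilyl ether of 14 | C[C@]1(OC(C)(C)O2)[C@@H]2[C@@H]3O[Si](C(C)(C)C)(C(C)(C)C)OC(C)(C)[C@@H]3[C@@H](/C=C/C)[C@]1(O[Si](C)(C)C)C=C
F2 | step 9 | ring-expanded C2–C3 trimethylsilyl enol ether | C[Si](C)(C)O/C1=C\C[C@H](C)/C=C/[C@H]2C(C)(C)O[Si](C(C)(C)C)(C(C)(C)C)O[C@H]2[C@@H]3OC(C)(C)O[C@]13C
F3 | step 7 | C8-allyl ketone | C[C@]1(OC(C)(C)O2)[C@@H]2[C@@H]3O[Si](C(C)(C)C)(C(C)(C)C)OC(C)(C)[C@@H]3[C@@H](CC=C)C1=O
F4 | step 3 | anti-epoxy ketone | CC1[C@H]2O[C@H]2[C@H](C(C)(C)O)CC1=O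
F5 | step 3 | trans-γ-hydroxy enone (C6 epimer of 6) | CC1=C[C@@H](O)[C@H](C(C)(C)O)CC1=O
F6 | step 3 | cis C6 4-nitrobenzoate | CC1=C[C@H](OC(=O)c2ccc(cc2)[N+](=O)[O-])[C@H](C(C)(C)O)CC1=O
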